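**Plan**
- Retrosynthesis: the aldehyde goes back to a silyl-protected allylic alcohol and the side-chain acetate to the aryl methyl ketone. The O1–C2 bond of the dihydrofuran ring is then cut together with the C3 O–acyl bond, giving an aryl isovalerate that carries a five-membered carbonate across the C3 and C2 oxygens. This is cut at C3–C2 into 5-acetylsalicylaldehyde and dihydroxyacetone acetonide.
- Forward: a proline aldol joins C3–C2, methylenation gives the exocyclic C=CH2, protecting-group exchange installs the carbonate and the aryl ester, and one palladium event closes the dihydrofuran ring. The side chain and the aldehyde are finished last.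
- Enabling feature: C2 is allylic to the C=CH2 group and its oxygen sits in the carbonate ring shared with the C3 oxygen, while the benzene ring carries the isovaleryl ester ortho to C3, six atoms from the C3 oxygen. Ionisation at C2 releases CO2 and a C3 alkoxide, which pulls the acyl group over and hands the phenoxide to the π-allyl.
- Stereochemistry: C3 and C2 come from the L-proline anti aldol and are carried into the ring with net retention at C2 (double inversion). The side-chain carbinol comes from Noyori transfer hydrogenation.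

Key step: step 9

Remark: 5-acetyl-2-hydroxybenzaldehyde (1) and 2,2-dimethyl-1,3-dioxan-5-one (3) are taken as purchased. The π-allyl intermediates 11 and 12 are written in their sigma-allyl form without the phosphine ligand.

Step 1
Reactants: 1 5-acetyl-2-hydroxybenzaldehyde
Product: 2 5-acetyl-2-(triisopropylsilyloxy)benzaldehyde
Conditions: TIPSCl, imidazole, DMF, rt
Reagents that add atoms: triisopropylsilyl chloride (CC(C)[Si](Cl)(C(C)C)C(C)C)
Why: Imidazole-mediated silylation of the acidic phenol; the bulky triisopropylsilyl ether should survive the enamine, ylide and dilute-acid steps and leave later under fluoride.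

Step 2
Reactants: 2 5-acetyl-2-(triisopropylsilyloxy)benzaldehyde; 3 2,2-dimethyl-1,3-dioxan-5-one
Product: 4 (4S)-4-[(S)-[5-acetyl-2-(triisopropylsilyloxy)phenyl](hydroxy)methyl]-2,2-dimethyl-1,3-dioxan-5-one
Conditions: L-proline (30 mol %), DMF, 4 °C
Reagents that add atoms: none
Why: Proline enamine aldol (List–Barbas type): the E-enamine of the cyclic ketone should add to the Re face of the aldehyde through the hydrogen-bonded Houk–List chair, giving the anti adduct and setting C3 (S) and C2 (4S in the dioxanone) together.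

Step 3
Reactants: 4 (4S)-4-[(S)-[5-acetyl-2-(triisopropylsilyloxy)phenyl](hydroxy)methyl]-2,2-dimethyl-1,3-dioxan-5-one
Product: 5 (4S)-4-[(S)-[5-acetyl-2-(triisopropylsilyloxy)phenyl](triethylsilyloxy)methyl]-2,2-dimethyl-1,3-dioxan-5-one
Conditions: TESOTf, 2,6-lutidine, CH2Cl2, −78 °C
Reagents that add atoms: triethylsilyl trifluoromethanesulfonate (CC[Si](CC)(CC)OS(=O)(=O)C(F)(F)F)
Why: Silylation of the aldol hydroxyl with a silyl triflate and a hindered base at low temperature should block retro-aldol and alkoxide chemistry in the next step without touching the epimerisable ketone.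

Step 4
Reactants: 5 (4S)-4-[(S)-[5-acetyl-2-(triisopropylsilyloxy)phenyl](triethylsilyloxy)methyl]-2,2-dimethyl-1,3-dioxan-5-one
Product: 6 (4R)-4-[(S)-[5-acetyl-2-(triisopropylsilyloxy)phenyl](triethylsilyloxy)methyl]-2,2-dimethyl-5-methylidene-1,3-dioxane
Conditions: Ph3PCH3Br, KN(SiMe3)2 (ylide preformed, 1.2 equiv), THF, −78 to 0 °C
Reagents that add atoms: methyltriphenylphosphonium bromide (C[P+](c1ccccc1)(c1ccccc1)c1ccccc1.[Br-])
Why: Wittig methylenation: the 5-oxo-1,3-dioxane carbonyl, flanked by two C–O bonds, is far more electrophilic than the aryl methyl ketone deactivated by the para silyloxy group, so a slight excess of ylide at low temperature should take it alone; no stereocentre is made and the ring-carbon descriptor changes to R only through the priority rules.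

Step 5
Reactants: 6 (4R)-4-[(S)-[5-acetyl-2-(triisopropylsilyloxy)phenyl](triethylsilyloxy)methyl]-2,2-dimethyl-5-methylidene-1,3-dioxane
Product: 7 1-[3-[(1S,2R)-1,2,4-trihydroxy-3-methylidenebutyl]-4-(triisopropylsilyloxy)phenyl]ethanone
Conditions: AcOH–THF–H2O (3:1:1), rt
Reagents that add atoms: none
Why: Acid hydrolysis of the isopropylidene ketal and the triethylsilyl ether in one operation; the aryl triisopropylsilyl ether and both stereocentres should be unaffected by dilute acetic acid.

Step 6
Reactants: 7 1-[3-[(1S,2R)-1,2,4-trihydroxy-3-methylidenebutyl]-4-(triisopropylsilyloxy)phenyl]ethanone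
Product: 8 1-[3-[(1S,2R)-4-(tert-butyldimethylsilyloxy)-1,2-dihydroxy-3-methylidenebutyl]-4-(triisopropylsilyloxy)phenyl]ethanone
Conditions: TBSCl (1.05 equiv), imidazole, CH2Cl2, −20 to 0 °C
Reagents that add atoms: tert-butyldimethylsilyl chloride (CC(C)(C)[Si](C)(C)Cl)
Why: Steric differentiation in silylation: the primary allylic hydroxyl should react well before the two secondary ones.

Step 7
Reactants: 8 1-[3-[(1S,2R)-4-(tert-butyldimethylsilyloxy)-1,2-dihydroxy-3-methylidenebutyl]-4-(triisopropylsilyloxy)phenyl]ethanone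
Product: 9 (4S,5R)-4-[5-acetyl-2-(triisopropylsilyloxy)phenyl]-5-[3-(tert-butyldimethylsilyloxy)prop-1-en-2-yl]-1,3-dioxolan-2-one
Conditions: CDI, DMAP (cat.), CH2Cl2, rt
Reagents that add atoms: 1,1'-carbonyldiimidazole (O=C(n1ccnc1)n1ccnc1)
Why: Carbonylation of the 1,2-diol with carbonyldiimidazole closes the five-membered carbonate without breaking a C–O bond, so the anti diol should give the cis-4,5-disubstituted carbonate that the key step needs.

Step 8
Reactants: 9 (4S,5R)-4-[5-acetyl-2-(triisopropylsilyloxy)phenyl]-5-[3-(tert-butyldimethylsilyloxy)prop-1-en-2-yl]-1,3-dioxolan-2-one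
Product: 10 4-acetyl-2-[(4S,5R)-5-[3-(tert-butyldimethylsilyloxy)prop-1-en-2-yl]-2-oxo-1,3-dioxolan-4-yl]phenyl 3-methylbutanoate
Conditions: isovaleric anhydride (2 equiv), CsF (1.5 equiv), DMF, 0 °C to rt
Reagents that add atoms: 3-methylbutanoic anhydride (CC(C)CC(=O)OC(=O)CC(C)C)
Why: Fluoride-promoted silyl-to-acyl exchange (Beaucage–Ogilvie type): fluoride should cleave the aryl Si–O bond of the acidic 4-acetylphenol much faster than the primary alkyl silyl ether, and the anhydride present acylates the phenoxide as it forms.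

Step 9
Reactants: 10 4-acetyl-2-[(4S,5R)-5-[3-(tert-butyldimethylsilyloxy)prop-1-en-2-yl]-2-oxo-1,3-dioxolan-4-yl]phenyl 3-methylbutanoate
Product: 13 (2R,3S)-5-acetyl-2-[3-(tert-butyldimethylsilyloxy)prop-1-en-2-yl]-2,3-dihydro-1-benzofuran-3-yl 3-methylbutanoate, via allylpalladium alkoxide 11 (not isolated), via allylpalladium phenoxide 12 (not isolated)
Conditions: Pd2(dba)3·CHCl3 (2.5 mol %), dppe (6 mol %), THF, 0 °C to rt
Reagents that add atoms: none
Why: Proposed new method: zerovalent palladium ionises the allylic C2–O bond of the carbonate anti to the metal (inversion), CO2 leaves, and the C3 alkoxide 11 attacks the ortho isovaleryl ester through a six-membered transition state, so the acyl group moves to the C3 oxygen and the 4-acetylphenoxide 12 is set free next to the π-allyl, which it then attacks at C2 anti to palladium. The closest known reaction types are the decarboxylative cycloadditions of vinyl ethylene carbonates, in which the alkoxide is intercepted by an external electrophile before ring closure on the π-allyl, and the intramolecular Tsuji–Trost etherification of phenols; the O-to-O acyl shift as the relay between them is the untested part, argued from the six-membered geometry and the roughly eight pKa units gained in going from an alkoxide to a 4-acetylphenoxide. The dihydrofuran ring closes in the 5-exo mode on the internal allyl carbon, the 7-endo attack on the CH2 terminus being slower. C2 is the only stereocentre made: two inversions give net retention of the carbonate configuration, so the cis carbonate should deliver the 2,3-trans ring, and any facial exchange of palladium through the CH2 terminus also leads to trans because that transition state keeps the allylpalladium unit away from the C3 acyloxy group; C3 is not touched. The step needs the acyl shift to outrun epoxide closure and hydride shift of the alkoxide, which the activated aryl ester secures, and it needs the phenoxide not to expel the C3 ester as an ortho-quinone methide, which the para acetyl group and the immediate intramolecular capture secure.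

Step 10
Reactants: 13 (2R,3S)-5-acetyl-2-[3-(tert-butyldimethylsilyloxy)prop-1-en-2-yl]-2,3-dihydro-1-benzofuran-3-yl 3-methylbutanoate
Product: 14 (2R,3S)-2-[3-(tert-butyldimethylsilyloxy)prop-1-en-2-yl]-5-[(1S)-1-hydroxyethyl]-2,3-dihydro-1-benzofuran-3-yl 3-methylbutanoate
Conditions: RuCl(p-cymene)[(S,S)-TsDPEN] (1 mol %), HCO2H–Et3N (5:2), CH2Cl2, rt
Reagents that add atoms: none
Why: Noyori asymmetric transfer hydrogenation of the aryl methyl ketone: the (S,S)-TsDPEN ruthenium hydride should deliver hydride through its six-membered transition state to give the (S)-carbinol under reagent control, leaving the esters, the alkene and the allylic ether alone.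

Step 11
Reactants: 14 (2R,3S)-2-[3-(tert-butyldimethylsilyloxy)prop-1-en-2-yl]-5-[(1S)-1-hydroxyethyl]-2,3-dihydro-1-benzofuran-3-yl 3-methylbutanoate
Product: 15 (2R,3S)-5-[(1S)-1-acetoxyethyl]-2-[3-(tert-butyldimethylsilyloxy)prop-1-en-2-yl]-2,3-dihydro-1-benzofuran-3-yl 3-methylbutanoate
Conditions: Ac2O, Et3N, DMAP (cat.), CH2Cl2, 0 °C
Reagents that add atoms: acetic anhydride (CC(=O)OC(C)=O)
Why: DMAP-catalysed acetylation of the only free hydroxyl; the aldehyde is still masked, so the nucleophilic catalyst has no acrolein to attack.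

Step 12
Reactants: 15 (2R,3S)-5-[(1S)-1-acetoxyethyl]-2-[3-(tert-butyldimethylsilyloxy)prop-1-en-2-yl]-2,3-dihydro-1-benzofuran-3-yl 3-methylbutanoate
Product: 16 (2R,3S)-5-[(1S)-1-acetoxyethyl]-2-(3-hydroxyprop-1-en-2-yl)-2,3-dihydro-1-benzofuran-3-yl 3-methylbutanoate
Conditions: HF·pyridine, pyridine, THF, 0 °C to rt
Reagents that add atoms: none
Why: Fluoride cleavage of the primary silyl ether under buffered conditions, which should neither move nor cleave either ester.

Step 13
Reactants: 16 (2R,3S)-5-[(1S)-1-acetoxyethyl]-2-(3-hydroxyprop-1-en-2-yl)-2,3-dihydro-1-benzofuran-3-yl 3-methylbutanoate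
Product: 17 (2R,3S)-5-[(1S)-1-acetoxyethyl]-2-(3-oxoprop-1-en-2-yl)-2,3-dihydro-1-benzofuran-3-yl 3-methylbutanoate
Conditions: Dess–Martin periodinane, NaHCO3, CH2Cl2, 0 °C to rt
Reagents that add atoms: none
Why: Dess–Martin oxidation of the primary allylic alcohol to the α-substituted acrolein under buffered, non-nucleophilic conditions, which should avoid loss of the C3 ester and opening of the allylic aryl ether.

**Compound list**
1 | 5-acetyl-2-hydroxybenzaldehyde | CC(=O)c1ccc(O)c(C=O)c1 | starting material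
2 | 5-acetyl-2-(triisopropylsilyloxy)benzaldehyde | CC(=O)c1ccc(O[Si](C(C)C)(C(C)C)C(C)C)c(C=O)c1 | intermediate
3 | 2,2-dimethyl-1,3-dioxan-5-one | CC1(C)OCC(=O)CO1 | starting material
4 | (4S)-4-[(S)-[5-acetyl-2-(triisopropylsilyloxy)phenyl](hydroxy)methyl]-2,2-dimethyl-1,3-dioxan-5-one | O[C@@H](c1cc(C(C)=O)ccc1O[Si](C(C)C)(C(C)C)C(C)C)[C@@H]1OC(C)(C)OCC1=O | intermediate
5 | (4S)-4-[(S)-[5-acetyl-2-(triisopropylsilyloxy)phenyl](triethylsilyloxy)methyl]-2,2-dimethyl-1,3-dioxan-5-one | CC[Si](CC)(CC)O[C@@H](c1cc(C(C)=O)ccc1O[Si](C(C)C)(C(C)C)C(C)C)[C@@H]1OC(C)(C)OCC1=O | intermediate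
6 | (4R)-4-[(S)-[5-acetyl-2-(triisopropylsilyloxy)phenyl](triethylsilyloxy)methyl]-2,2-dimethyl-5-methylidene-1,3-dioxane | CC[Si](CC)(CC)O[C@@H](c1cc(C(C)=O)ccc1O[Si](C(C)C)(C(C)C)C(C)C)[C@@H]1OC(C)(C)OCC1=C | intermediate
7 | 1-[3-[(1S,2R)-1,2,4-trihydroxy-3-methylidenebutyl]-4-(triisopropylsilyloxy)phenyl]ethanone | O[C@@H](c1cc(C(C)=O)ccc1O[Si](C(C)C)(C(C)C)C(C)C)[C@H](O)C(=C)CO | intermediate
8 | 1-[3-[(1S,2R)-4-(tert-butyldimethylsilyloxy)-1,2-dihydroxy-3-methylidenebutyl]-4-(triisopropylsilyloxy)phenyl]ethanone | O[C@@H](c1cc(C(C)=O)ccc1O[Si](C(C)C)(C(C)C)C(C)C)[C@H](O)C(=C)CO[Si](C)(C)C(C)(C)C | intermediate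
9 | (4S,5R)-4-[5-acetyl-2-(triisopropylsilyloxy)phenyl]-5-[3-(tert-butyldimethylsilyloxy)prop-1-en-2-yl]-1,3-dioxolan-2-one | O=C1O[C@@H](c2cc(C(C)=O)ccc2O[Si](C(C)C)(C(C)C)C(C)C)[C@@H](C(=C)CO[Si](C)(C)C(C)(C)C)O1 | intermediate
10 | 4-acetyl-2-[(4S,5R)-5-[3-(tert-butyldimethylsilyloxy)prop-1-en-2-yl]-2-oxo-1,3-dioxolan-4-yl]phenyl 3-methylbutanoate | O=C1O[C@@H](c2cc(C(C)=O)ccc2OC(=O)CC(C)C)[C@@H](C(=C)CO[Si](C)(C)C(C)(C)C)O1 | intermediate
11 | allylpalladium alkoxide zwitterion from 10 after loss of CO2 (sigma-allyl form, phosphine not drawn) | [O-][C@@H](c1cc(C(C)=O)ccc1OC(=O)CC(C)C)C=C(C[Pd+])CO[Si](C)(C)C(C)(C)C | intermediate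
12 | allylpalladium phenoxide zwitterion after the acyl shift (sigma-allyl form, phosphine not drawn) | [O-]c1ccc(C(C)=O)cc1[C@H](OC(=O)CC(C)C)C=C(C[Pd+])CO[Si](C)(C)C(C)(C)C | intermediate
13 | (2R,3S)-5-acetyl-2-[3-(tert-butyldimethylsilyloxy)prop-1-en-2-yl]-2,3-dihydro-1-benzofuran-3-yl 3-methylbutanoate | C=C(CO[Si](C)(C)C(C)(C)C)[C@H]1Oc2ccc(C(C)=O)cc2[C@@H]1OC(=O)CC(C)C | intermediate
14 | (2R,3S)-2-[3-(tert-butyldimethylsilyloxy)prop-1-en-2-yl]-5-[(1S)-1-hydroxyethyl]-2,3-dihydro-1-benzofuran-3-yl 3-methylbutanoate | C=C(CO[Si](C)(C)C(C)(C)C)[C@H]1Oc2ccc([C@H](C)O)cc2[C@@H]1OC(=O)CC(C)C | intermediate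
15 | (2R,3S)-5-[(1S)-1-acetoxyethyl]-2-[3-(tert-butyldimethylsilyloxy)prop-1-en-2-yl]-2,3-dihydro-1-benzofuran-3-yl 3-methylbutanoate | C=C(CO[Si](C)(C)C(C)(C)C)[C@H]1Oc2ccc([C@H](C)OC(C)=O)cc2[C@@H]1OC(=O)CC(C)C | intermediate
16 | (2R,3S)-5-[(1S)-1-acetoxyethyl]-2-(3-hydroxyprop-1-en-2-yl)-2,3-dihydro-1-benzofuran-3-yl 3-methylbutanoate | C=C(CO)[C@H]1Oc2ccc([C@H](C)OC(C)=O)cc2[C@@H]1OC(=O)CC(C)C | intermediate
17 | (2R,3S)-5-[(1S)-1-acetoxyethyl]-2-(3-oxoprop-1-en-2-yl)-2,3-dihydro-1-benzofuran-3-yl 3-methylbutanoate | C=C(C=O)[C@H]1Oc2ccc([C@H](C)OC(C)=O)cc2[C@@H]1OC(=O)CC(C)C | target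

Total step count: 13. Longest linear sequence: 13 steps (1 to 17).

**Steps most likely to fail**

Step 9 (proposed new method). The acyl shift may lag behind other reactions of the allylpalladium alkoxide, namely closure to the vinyl epoxide, hydride shift to an aryl ketone, or intermolecular acyl transfer. Prolonged contact with the catalyst may also re-ionise the allylic aryl ether and erode the C2 configuration. The fallback uses known chemistry and sets out from 9. Buffered fluoride (KHF2 in MeOH, or TBAF–AcOH in THF at 0 °C) cleaves only the aryl silyl ether to give (4S,5R)-4-(5-acetyl-2-hydroxyphenyl)-5-[3-(tert-butyldimethylsilyloxy)prop-1-en-2-yl]-1,3-dioxolan-2-one F1. Pd(PPh3)4 in THF then effects the intramolecular decarboxylative Tsuji–Trost etherification with the free phenol as pronucleophile, again with double inversion, to give 1-[(2R,3S)-2-[3-(tert-butyldimethylsilyloxy)prop-1-en-2-yl]-3-hydroxy-2,3-dihydro-1-benzofuran-5-yl]ethanone F2. Esterification with isovaleryl chloride, pyridine and DMAP returns to the route at 13.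

Step 4. The ylide may also methylenate the aryl ketone, or act as a base and enolise the dioxanone, leading to epimerisation next to the carbonyl or β-elimination of the silyloxy group. The fallback sets out from 3 and keeps the aryl ketone out of the molecule until the alkene is in place. 3 is combined under the step 2 conditions with 5-bromo-2-(triisopropylsilyloxy)benzaldehyde F3 (from 5-bromosalicylaldehyde and TIPSCl) to give (4S)-4-[(S)-[5-bromo-2-(triisopropylsilyloxy)phenyl](hydroxy)methyl]-2,2-dimethyl-1,3-dioxan-5-one F4. Silylation as in step 3 gives the triethylsilyl ether F5. Methylenation with Ph3P=CH2 gives (4R)-4-[(S)-[5-bromo-2-(triisopropylsilyloxy)phenyl](triethylsilyloxy)methyl]-2,2-dimethyl-5-methylidene-1,3-dioxane F6; no second ketone competes, and a non-basic titanium methylidene reagent can replace the ylide if it epimerises the ketone. Stille coupling with tributyl(1-ethoxyvinyl)stannane and Pd(PPh3)4 in toluene at 100 °C gives the 1-ethoxyvinyl arene F7. The aqueous acetic acid of step 5 then hydrolyses the enol ether, the ketal and the triethylsilyl ether together and returns to the route at 7.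

Step 2. Enamine addition to the hindered, donor-substituted aldehyde may be slow, and long reaction times allow retro-aldol equilibration that erodes the anti selectivity. The fallback sets out from 3 and replaces catalyst control by a closed boron transition state followed by resolution. Enolisation with (c-C6H11)2BCl and Et3N in Et2O at −78 °C gives 5-(dicyclohexylboryloxy)-2,2-dimethyl-4H-1,3-dioxine F8. Its fixed E geometry should add to 2 through the Zimmerman–Traxler chair to give the racemic anti aldol, that is 4 together with its enantiomer (4R)-4-[(R)-[5-acetyl-2-(triisopropylsilyloxy)phenyl](hydroxy)methyl]-2,2-dimethyl-1,3-dioxan-5-one F9. Preparative chromatography on a chiral stationary phase separates the two and returns to the route at 4.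

**Further compounds**
F1 | step 9 | (4S,5R)-4-(5-acetyl-2-hydroxyphenyl)-5-[3-(tert-butyldimethylsilyloxy)prop-1-en-2-yl]-1,3-dioxolan-2-one | O=C1O[C@@H](c2cc(C(C)=O)ccc2O)[C@@H](C(=C)CO[Si](C)(C)C(C)(C)C)O1
F2 | step 9 | 1-[(2R,3S)-2-[3-(tert-butyldimethylsilyloxy)prop-1-en-2-yl]-3-hydroxy-2,3-dihydro-1-benzofuran-5-yl]ethanone | C=C(CO[Si](C)(C)C(C)(C)C)[C@H]1Oc2ccc(C(C)=O)cc2[C@@H]1O
F3 | step 4 | 5-bromo-2-(triisopropylsilyloxy)benzaldehyde | O=Cc1cc(Br)ccc1O[Si](C(C)C)(C(C)C)C(C)C
F4 | step 4 | (4S)-4-[(S)-[5-bromo-2-(triisopropylsilyloxy)phenyl](hydroxy)methyl]-2,2-dimethyl-1,3-dioxan-5-one | O[C@@H](c1cc(Br)ccc1O[Si](C(C)C)(C(C)C)C(C)C)[C@@H]1OC(C)(C)OCC1=O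
F5 | step 4 | (4S)-4-[(S)-[5-bromo-2-(triisopropylsilyloxy)phenyl](triethylsilyloxy)methyl]-2,2-dimethyl-1,3-dioxan-5-one | CC[Si](CC)(CC)O[C@@H](c1cc(Br)ccc1O[Si](C(C)C)(C(C)C)C(C)C)[C@@H]1OC(C)(C)OCC1=O
F6 | step 4 | (4R)-4-[(S)-[5-bromo-2-(triisopropylsilyloxy)phenyl](triethylsilyloxy)methyl]-2,2-dimethyl-5-methylidene-1,3-dioxane | CC[Si](CC)(CC)O[C@@H](c1cc(Br)ccc1O[Si](C(C)C)(C(C)C)C(C)C)[C@@H]1OC(C)(C)OCC1=C
F7 | step 4 | (4R)-4-[(S)-[5-(1-ethoxyvinyl)-2-(triisopropylsilyloxy)phenyl](triethylsilyloxy)methyl]-2,2-dimethyl-5-methylidene-1,3-dioxane | CC[Si](CC)(CC)O[C@@H](c1cc(C(=C)OCC)ccc1O[Si](C(C)C)(C(C)C)C(C)C)[C@@H]1OC(C)(C)OCC1=C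
F8 | step 2 | 5-(dicyclohexylboryloxy)-2,2-dimethyl-4H-1,3-dioxine | CC1(C)OCC(OB(C2CCCCC2)C2CCCCC2)=CO1
F9 | step 2 | (4R)-4-[(R)-[5-acetyl-2-(triisopropylsilyloxy)phenyl](hydroxy)methyl]-2,2-dimethyl-1,3-dioxan-5-one | O[C@H](c1cc(C(C)=O)ccc1O[Si](C(C)C)(C(C)C)C(C)C)[C@H]1OC(C)(C)OCC1=O
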